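Ring B (the cycloheptadiene C7–C8–C9–C13–C14–C15–C16) is traced back to a trans-fused cyclohexanone by excising C13, the diene carbon that carries the lactone's O–CMe2 branch and sits between C9 and the ring CH (C14). The bicyclo[3.3.1]nonane C/D unit with all six stereocentres is completed first on this cyclohexane. In the key step the dibromocarbene adduct of the kinetic silyl enol ether undergoes Br/Mg exchange, addition to acetone and cyclopropyl-to-allyl ring opening: one operation expands ring B from six to seven atoms, installs the C13=C14 alkene and attaches C12 with its oxygen. Enol triflation at C9, Negishi coupling and lactonisation then close ring A.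

Key step: step 17

Remarks (text locants only, not part of any SMILES): C1 = bridgehead C bearing CO2Me; C2 = CH2; C3 = C(OH)Me; C4 = ketone; C5 = bridgehead C–Me; C6 = CH2; C7 = ring-fusion CH; C8 = diene C–Me; C9 = diene C bearing CH2CO2; C10/C11 = lactone CH2/C=O; C12 = CMe2–O; C13 = diene C bearing C12; C14 = ring =CH; C15 = ring CH2; C16 = ring-fusion C–Me; C17 = spiro-epoxide carbon. Ring A = lactone; ring B = C7, C8, C9, C13, C14, C15, C16; ring C = C16, C1, C17, C5, C6, C7; ring D = C1, C2, C3, C4, C5, C17. β is the face of the C16 methyl.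
Assumption: the chiral-imine Michael addition of step 1 follows its established facial sense, so that (R)-2 gives (R)-5; compounds 1 (racemic) and 28 (solution) are taken as commercial.

Step 1
Reactants: 1 7-methyl-1,4-dioxaspiro[4.5]decan-8-one (racemic); 2 (R)-1-phenylethylamine; 3 ethyl vinyl ketone
Product: 5 (R)-7-methyl-7-(3-oxopentyl)-1,4-dioxaspiro[4.5]decan-8-one, via ketimine 4 (not isolated)
Conditions: 2, TsOH (cat.), toluene, reflux, Dean–Stark; then 3, THF, 40 °C; then 20% aq. AcOH, rt
Reagents that add atoms: water, O
Why: Auxiliary-controlled deracemising Michael addition: the ketimine reacts through its more substituted secondary enamine tautomer in an aza-ene-like transition state in which the (R)-1-phenylethyl group shields one enamine face, so quaternary C16 should form with (R) configuration before aqueous acid hydrolyses the imine.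

Step 2
Reactants: 5 (R)-7-methyl-7-(3-oxopentyl)-1,4-dioxaspiro[4.5]decan-8-one
Product: 6 bicyclic enone (8a'R)-5',8a'-dimethyl-3',4',8',8a'-tetrahydro-1'H-spiro[1,3-dioxolane-2,2'-naphthalen]-6'(7'H)-one
Conditions: NaOMe, MeOH, 0 to 50 °C
Reagents that add atoms: none
Why: Intramolecular aldol condensation (ring-closing half of a Robinson annulation): the CH2 of the ethyl ketone adds to the ring ketone and dehydration gives the tetrasubstituted enone, leaving the quaternary centre untouched.

Step 3
Reactants: 6 bicyclic enone
Product: 7 trans-fused dioxolane decalol (C7–H α; C8–Me α; C9–OH β)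
Conditions: Li (excess), NH3(l), THF, EtOH, −78 to −33 °C; then NH4Cl
Reagents that add atoms: none
Why: Dissolving-metal (Birch-type) reduction: C7 of the enone radical anion is protonated axially, anti to the axial C16 methyl, which sets the trans ring fusion, and with ethanol present the ketone is reduced on to the equatorial C9 alcohol, so the ring-B ketone leaves the step masked.

Step 4
Reactants: 7 trans-fused dioxolane decalol
Product: 8 tert-butyldimethylsilyl ether of 7
Conditions: TBSCl, imidazole, DMF, rt
Reagents that add atoms: tert-butyldimethylsilyl chloride, CC(C)(C)[Si](C)(C)Cl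
Why: Silylation of the secondary alcohol (substitution at silicon) makes ring B a spectator for steps 5 to 12.

Step 5
Reactants: 8 tert-butyldimethylsilyl ether
Product: 9 ring-C ketone (C17=O) with C9–OTBS
Conditions: PPTS, acetone/H2O, 60 °C
Reagents that add atoms: water, O
Why: Acid-catalysed hydrolysis of the dioxolane via the oxocarbenium ion unmasks the C17 ketone; the secondary silyl ether should be stable to pyridinium tosylate.

Step 6
Reactants: 9 ring-C ketone
Product: 10 C5-methyl ketone (equatorial epimer drawn)
Conditions: LiN(iPr)2, THF, −78 °C; MeI, −78 to −20 °C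
Reagents that add atoms: iodomethane, CI
Why: Kinetic enolate alkylation (SN2): the base removes a hydrogen from the unhindered C5 methylene rather than from the neopentyl C1 methylene next to quaternary C16, and the new C5 centre is epimerisable and later becomes quaternary, so its configuration is of no consequence.

Step 7
Reactants: 10 C5-methyl ketone
Product: 11 methyl β-keto ester (CO2Me on C1; keto form drawn)
Conditions: NaH, (MeO)2CO, KH (cat.), THF, reflux; AcOH quench
Reagents that add atoms: dimethyl carbonate, COC(=O)OC
Why: Crossed Claisen condensation under equilibrating conditions: acylation at methyl-bearing C5 would give a non-enolisable β-keto ester and is reversible, so the product should accumulate as the stabilised sodium enolate of the C1 β-keto ester.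

Step 8
Reactants: 11 methyl β-keto ester; 12 methacrolein
Product: 14 bicyclo[3.3.1]nonanone hydroxy ester (C17 ketone; C4 hydroxyl; C3/C4 epimers), via keto aldehyde 13 (not isolated)
Conditions: 12, DBU (cat.), MeCN, 0 °C; then KOtBu (cat.), tBuOH/THF, 0 °C to rt
Reagents that add atoms: none
Why: Michael–aldol annulation to a bicyclo[3.3.1]nonan-9-one: the β-keto ester enolate adds to the enal on the face of C1 anti to the vicinal axial C16 methyl (setting C1), and the C5 enolate then closes ring D by exo-trig aldol addition on the face dictated by the tether (setting C5), while C3 and C4 form as epimer mixtures that converge in steps 10 and 11.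

Step 9
Reactants: 14 bicyclo[3.3.1]nonanone hydroxy ester
Product: 15 exocyclic methylene hydroxy ester (C17=CH2)
Conditions: Cp2TiMe2 (excess), toluene/THF, 70 °C, dark
Reagents that add atoms: dimethyltitanocene, C[Ti](C)(C1C=CC=C1)C1C=CC=C1
Why: Carbonyl methylenation by the titanium methylidene Cp2Ti=CH2 generated thermally (oxatitanacyclobutane formation and cycloreversion), a non-basic reagent that should reach the doubly neopentyl C17 ketone, tolerate the hydroxyl as its titanium alkoxide and react with the ketone faster than with the hindered ester.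

Step 10
Reactants: 15 exocyclic methylene hydroxy ester
Product: 16 C4 ketone (C3 epimers)
Conditions: Dess–Martin periodinane, NaHCO3, CH2Cl2, rt
Reagents that add atoms: none
Why: Dess–Martin oxidation of the secondary C4 alcohol gives the same ketone from both C4 epimers.

Step 11
Reactants: 16 C4 ketone
Product: 17 α-ketol (C3–OH exo; C3–Me endo)
Conditions: KN(SiMe3)2, THF, −78 °C; 2-(phenylsulfonyl)-3-phenyloxaziridine, −78 °C; NH4Cl
Reagents that add atoms: 2-(phenylsulfonyl)-3-phenyloxaziridine, O=S(=O)(c1ccccc1)N1OC1c1ccccc1
Why: Enolate α-hydroxylation with an N-sulfonyloxaziridine: C3 is the only enolisable position of the C4 ketone, and the oxidant should attack the exo face of the enolate (syn to the one-carbon bridge C17, away from the ring-C bridge), placing the hydroxyl exo and the methyl endo as in the target.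

Step 12
Reactants: 17 α-ketol
Product: 18 spiro-epoxide with C9–OTBS
Conditions: mCPBA, NaHCO3, CH2Cl2, 0 °C to rt
Reagents that add atoms: 3-chloroperoxybenzoic acid, OOC(=O)c1cccc(Cl)c1
Why: Prilezhaev epoxidation of the only alkene: the methylene face toward ring C is shielded by the axial C16 methyl (1,3-relationship) and the C3 hydroxyl on the ring-D side can hydrogen-bond to the peracid, so oxygen should be delivered from the ring-D face, setting C17.

Step 13
Reactants: 18 spiro-epoxide with C9–OTBS
Product: 19 C9 alcohol
Conditions: Bu4NF, AcOH, THF, rt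
Reagents that add atoms: none
Why: Fluoride-mediated desilylation of the secondary silyl ether, buffered with acetic acid to protect the α-ketol and the epoxide.

Step 14
Reactants: 19 C9 alcohol
Product: 20 ring-B cyclohexanone (C9=O)
Conditions: Dess–Martin periodinane, NaHCO3, CH2Cl2, rt
Reagents that add atoms: none
Why: Dess–Martin oxidation of the secondary C9 alcohol regenerates the ring-B ketone; the tertiary alcohol cannot be oxidised.

Step 15
Reactants: 20 ring-B cyclohexanone
Product: 21 bis(trimethylsilyl) compound (C9–C14 silyl enol ether; C3–OSiMe3)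
Conditions: Me3SiCl, THF, −78 °C; LiN(iPr)2 added (internal quench), −78 to 0 °C
Reagents that add atoms: chlorotrimethylsilane, C[Si](C)(C)Cl
Why: Kinetic silyl enol ether formation: the ring-B ketone is the only enolisable carbonyl (the C4 ketone and the ester have no α-hydrogen), the amide base removes the C14 methylene hydrogen rather than the C8 methine hydrogen, and the tertiary alkoxide is silylated as well, which shields it in step 16.

Step 16
Reactants: 21 bis(trimethylsilyl) compound
Product: 22 gem-dibromocyclopropane (CBr2 bridging C9 and C14)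
Conditions: CHBr3, KOtBu, pentane, −40 to −15 °C; crude adduct used at once
Reagents that add atoms: bromoform, BrC(Br)Br
Why: Cheletropic addition of dibromocarbene (α-elimination of bromoform) to the electron-rich silyl enol ether, the only alkene present; the face of addition (expected anti to the C16 methyl) does not matter because C9 and C14 become trigonal again in step 17.

Step 17
Reactants: 22 gem-dibromocyclopropane; 23 acetone
Product: 26 ring-expanded cycloheptenone diol (C9 ketone; C13 bearing CMe2OH; C13=C14), via magnesium carbenoid 24 (not isolated), via bromo alkoxide 25 (not isolated)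
Conditions: iPrMgCl·LiCl, THF, −78 °C; 23, −78 to −40 °C; Bu4NF, −40 °C to rt; NH4Cl
Reagents that add atoms: none
Why: Bromine–magnesium exchange at the exo bromine (anti to the six-membered ring, syn to the siloxy oxygen) should give a configurationally stable cyclopropylmagnesium carbenoid that adds to acetone with retention, leaving the endo bromine in place. Fluoride then frees the cyclopropanolate, whose oxygen lone pair drives ionisation of the endo C–Br bond with concerted disrotatory two-electron electrocyclic opening of the C9–C14 bond (cyclopropyl-to-allyl cation rearrangement), so the six-membered ring becomes the seven-membered 2-substituted cyclohept-2-enone. The closest known reaction types are the ring expansion of 1-siloxy-7-halobicyclo[4.1.0]heptanes to 2-halo- or 2-alkylcyclohept-2-enones and the trapping of α-bromocyclopropyl magnesium or lithium carbenoids with carbonyl compounds. No ring is closed and no stereocentre is created; C9 and C14 become trigonal and the cyclopropane descriptors are erased. The step needs exchange to outrun attack on the C4 ketone, the ester and the epoxide (the exchange is very fast at −78 °C and these groups are neopentyl or non-enolisable and hindered) and needs the endo bromide to be the one that leaves (secured by exchanging the more accessible, oxygen-coordinated exo bromine).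

Step 18
Reactants: 26 ring-expanded cycloheptenone diol
Product: 27 dienyl triflate (C9–OTf; C8=C9; C13=C14)
Conditions: LiN(iPr)2 (3.5 equiv), THF, −78 °C; PhNTf2, −78 to 0 °C; NH4Cl
Reagents that add atoms: N-phenylbis(trifluoromethanesulfonimide), O=S(=O)(N(c1ccccc1)S(=O)(=O)C(F)(F)F)C(F)(F)F
Why: Enol triflate formation: after deprotonation of both tertiary hydroxyls the base removes the only α-hydrogen of the enone (C8–H) and the cross-conjugated lithium enolate is sulfonylated on oxygen, which creates the tetrasubstituted C8=C9 alkene and removes the C8 stereocentre.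

Step 19
Reactants: 27 dienyl triflate; 28 (2-ethoxy-2-oxoethyl)zinc bromide
Product: 30 CNP0605450.1 (target), via hydroxy ester 29 (not isolated)
Conditions: Pd2(dba)3 (cat.), XPhos (cat.), 28 (excess), THF, 60 °C; AcOH quench at 0 °C
Reagents that add atoms: none
Why: Negishi cross-coupling of the Reformatsky-type zinc ester enolate with the dienyl triflate (oxidative addition, transmetalation, reductive elimination) attaches CH2CO2Et to C9 without moving the diene, and the neighbouring tertiary zinc alkoxide should then close ring A by 6-exo-trig acyl substitution with loss of ethoxide; no stereocentre is formed.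

Compound list
1 | 7-methyl-1,4-dioxaspiro[4.5]decan-8-one (racemic) | CC1CC2(OCCO2)CCC1=O | starting material
2 | (R)-1-phenylethylamine | C[C@@H](N)c1ccccc1 | starting material
3 | ethyl vinyl ketone (pent-1-en-3-one) | CCC(=O)C=C | starting material
4 | N-[(R)-1-phenylethyl] ketimine of 1 (not isolated) | CC1CC2(OCCO2)CCC1=N[C@H](C)c1ccccc1 | intermediate
5 | (R)-7-methyl-7-(3-oxopentyl)-1,4-dioxaspiro[4.5]decan-8-one | CCC(=O)CC[C@]1(C)CC2(OCCO2)CCC1=O | intermediate
6 | (8a'R)-5',8a'-dimethyl-3',4',8',8a'-tetrahydro-1'H-spiro[1,3-dioxolane-2,2'-naphthalen]-6'(7'H)-one | CC1=C2CCC3(OCCO3)C[C@@]2(C)CCC1=O | intermediate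
7 | trans-fused dioxolane decalol (C7–H α, C8–Me α, C9–OH β, C16–Me β) | C1C2(OCCO2)CC[C@H]3[C@H](C)[C@@H](O)CC[C@@]31C | intermediate
8 | tert-butyldimethylsilyl ether of 7 | C1C2(OCCO2)CC[C@H]3[C@H](C)[C@@H](O[Si](C)(C)C(C)(C)C)CC[C@@]31C | intermediate
9 | ring-C ketone (C17=O) with C9–OTBS | C1C(=O)CC[C@H]3[C@H](C)[C@@H](O[Si](C)(C)C(C)(C)C)CC[C@@]31C | intermediate
10 | C5-methyl ketone (equatorial C5 epimer drawn) | C1C(=O)[C@@H](C)C[C@H]3[C@H](C)[C@@H](O[Si](C)(C)C(C)(C)C)CC[C@@]31C | intermediate
11 | methyl β-keto ester, CO2Me on C1 (keto form, equatorial ester drawn) | COC(=O)[C@H]1C(=O)[C@@H](C)C[C@H]3[C@H](C)[C@@H](O[Si](C)(C)C(C)(C)C)CC[C@@]31C | intermediate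
12 | methacrolein (2-methylprop-2-enal) | CC(=C)C=O | starting material
13 | C1-quaternary keto aldehyde, Michael adduct (not isolated; C3 epimers) | COC(=O)[C@@]1(CC(C)C=O)C(=O)[C@@H](C)C[C@H]3[C@H](C)[C@@H](O[Si](C)(C)C(C)(C)C)CC[C@@]31C | intermediate
14 | bicyclo[3.3.1]nonan-9-one hydroxy ester (C17=O, C4–OH; C3/C4 epimers) | COC(=O)[C@]12CC(C)C(O)[C@](C)(C[C@H]3[C@H](C)[C@@H](O[Si](C)(C)C(C)(C)C)CC[C@@]31C)C2=O | intermediate
15 | exocyclic methylene hydroxy ester (C17=CH2; C3/C4 epimers) | COC(=O)[C@]12CC(C)C(O)[C@](C)(C[C@H]3[C@H](C)[C@@H](O[Si](C)(C)C(C)(C)C)CC[C@@]31C)C2=C | intermediate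
16 | C4 ketone (C3 epimers) | COC(=O)[C@]12CC(C)C(=O)[C@](C)(C[C@H]3[C@H](C)[C@@H](O[Si](C)(C)C(C)(C)C)CC[C@@]31C)C2=C | intermediate
17 | α-ketol (C3–OH exo, C3–Me endo) | COC(=O)[C@]12C[C@@](C)(O)C(=O)[C@](C)(C[C@H]3[C@H](C)[C@@H](O[Si](C)(C)C(C)(C)C)CC[C@@]31C)C2=C | intermediate
18 | spiro-epoxide with C9–OTBS | COC(=O)[C@]12C[C@@](C)(O)C(=O)[C@](C)(C[C@H]3[C@H](C)[C@@H](O[Si](C)(C)C(C)(C)C)CC[C@@]31C)[C@]21CO1 | intermediate
19 | C9 alcohol | COC(=O)[C@]12C[C@@](C)(O)C(=O)[C@](C)(C[C@H]3[C@H](C)[C@@H](O)CC[C@@]31C)[C@]21CO1 | intermediate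
20 | ring-B cyclohexanone (C9=O) | COC(=O)[C@]12C[C@@](C)(O)C(=O)[C@](C)(C[C@H]3[C@H](C)C(=O)CC[C@@]31C)[C@]21CO1 | intermediate
21 | bis(trimethylsilyl) compound (C9–C14 silyl enol ether, C3–OSiMe3) | COC(=O)[C@]12C[C@@](C)(O[Si](C)(C)C)C(=O)[C@](C)(C[C@H]3[C@H](C)C(O[Si](C)(C)C)=CC[C@@]31C)[C@]21CO1 | intermediate
22 | gem-dibromocyclopropane (α-face adduct drawn) | COC(=O)[C@]12C[C@@](C)(O[Si](C)(C)C)C(=O)[C@](C)(C[C@H]3[C@H](C)[C@@]4(O[Si](C)(C)C)[C@H](C4(Br)Br)C[C@@]31C)[C@]21CO1 | intermediate
23 | acetone | CC(C)=O | starting material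
24 | exo-chloromagnesio endo-bromo cyclopropyl carbenoid (not isolated) | COC(=O)[C@]12C[C@@](C)(O[Si](C)(C)C)C(=O)[C@](C)(C[C@H]3[C@H](C)[C@@]4(O[Si](C)(C)C)[C@H]([C@]4(Br)[Mg]Cl)C[C@@]31C)[C@]21CO1 | intermediate
25 | endo-bromo cyclopropyl chloromagnesium alkoxide (not isolated) | COC(=O)[C@]12C[C@@](C)(O[Si](C)(C)C)C(=O)[C@](C)(C[C@H]3[C@H](C)[C@@]4(O[Si](C)(C)C)[C@H]([C@]4(Br)C(C)(C)O[Mg]Cl)C[C@@]31C)[C@]21CO1 | intermediate
26 | ring-expanded cycloheptenone diol (C9=O, C13–CMe2OH, C13=C14) | COC(=O)[C@]12C[C@@](C)(O)C(=O)[C@](C)(C[C@H]3[C@H](C)C(=O)C(C(C)(C)O)=CC[C@@]31C)[C@]21CO1 | intermediate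
27 | dienyl triflate (C9–OTf) | COC(=O)[C@]12C[C@@](C)(O)C(=O)[C@](C)(C[C@H]3C(C)=C(OS(=O)(=O)C(F)(F)F)C(C(C)(C)O)=CC[C@@]31C)[C@]21CO1 | intermediate
28 | (2-ethoxy-2-oxoethyl)zinc bromide | CCOC(=O)C[Zn]Br | starting material
29 | hydroxy ethyl ester (not isolated) | COC(=O)[C@]12C[C@@](C)(O)C(=O)[C@](C)(C[C@H]3C(C)=C(CC(=O)OCC)C(C(C)(C)O)=CC[C@@]31C)[C@]21CO1 | intermediate
30 | CNP0605450.1 | COC(=O)[C@]12C[C@@](C)(O)C(=O)[C@](C)(C[C@H]3C(C)=C4CC(=O)OC(C)(C)C4=CC[C@@]31C)[C@]21CO1 | target

Total step count: 19. Longest linear sequence: 19 steps (1 to 30).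

Steps most likely to fail

Step 17 (key step). The cyclopropylmagnesium carbenoid may collapse by α-elimination or by β-elimination of siloxide, or may be protonated or may enolise acetone instead of adding to it, before the ring opens. The fallback sets out from 22 and returns to the route at 30. Treatment of 22 with Bu4NF alone triggers the same ring expansion without the exchange and should give the 2-bromocyclohept-2-enone F1. Suzuki–Miyaura coupling with isopropenylboronic acid pinacol ester (Pd(PPh3)4, K3PO4, dioxane/H2O) would give the isopropenyl dienone F2. Enol triflation as in step 18 would give the trienyl triflate F3, and Negishi coupling with (2-tert-butoxy-2-oxoethyl)zinc bromide the tert-butyl ester F4. Ring A would then be closed under neutral conditions by a Co(salen)-catalysed hydrogen-atom-transfer/radical-polar-crossover hydro-acyloxylation of the isopropenyl group (N-fluoro-2,4,6-trimethylpyridinium salt, (Me2SiH)2O), the ester oxygen trapping the allylic cation at C12 with loss of isobutene.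

Step 9. Methylenation of the doubly neopentyl ketone may be slower than thermal retro-aldol opening of the β-hydroxy ketone or than attack on the ester. The fallback sets out from 14 and returns at 15. Silylation (Et3SiCl, imidazole) would give the triethylsilyl ether F5. Addition of Me3SiCH2Li/CeCl3 (THF, −78 °C) to the C17 ketone would give the β-hydroxysilane F6. HF·pyridine (THF, 0 °C) would then effect the Peterson elimination and remove the triethylsilyl group; the hindered secondary TBS ether is expected to survive brief exposure.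

Step 19. Oxidative addition and transmetalation at the tetrasubstituted, doubly flanked dienyl triflate may be slow, the zinc enolate may be consumed by the free hydroxyls, and the deconjugated lactone could isomerise if its enolate is protonated at the γ-position on work-up. The fallback sets out from 27 and returns at 29. It reverses the polarity: Miyaura borylation (B2pin2, PdCl2(PPh3)2, PPh3, KOPh, toluene, 50 °C) would give the dienyl pinacol boronate F7. Suzuki–Miyaura coupling with ethyl bromoacetate (Pd(OAc)2, P(o-tol)3, K3PO4, THF/H2O) would give the hydroxy ester 29, which lactonises to 30 (catalytic Ti(OiPr)4 if required).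

Further compounds
F1 | step 17 | 2-bromocyclohept-2-enone (C9=O, C13–Br, C13=C14) | COC(=O)[C@]12C[C@@](C)(O)C(=O)[C@](C)(C[C@H]3[C@H](C)C(=O)C(Br)=CC[C@@]31C)[C@]21CO1
F2 | step 17 | isopropenyl dienone (C13–C(Me)=CH2) | COC(=O)[C@]12C[C@@](C)(O)C(=O)[C@](C)(C[C@H]3[C@H](C)C(=O)C(C(C)=C)=CC[C@@]31C)[C@]21CO1
F3 | step 17 | trienyl triflate (C9–OTf, C13–isopropenyl) | COC(=O)[C@]12C[C@@](C)(O)C(=O)[C@](C)(C[C@H]3C(C)=C(OS(=O)(=O)C(F)(F)F)C(C(C)=C)=CC[C@@]31C)[C@]21CO1
F4 | step 17 | tert-butyl ester (C9–CH2CO2tBu, C13–isopropenyl) | COC(=O)[C@]12C[C@@](C)(O)C(=O)[C@](C)(C[C@H]3C(C)=C(CC(=O)OC(C)(C)C)C(C(C)=C)=CC[C@@]31C)[C@]21CO1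
F5 | step 9 | C4 triethylsilyl ether of 14 | COC(=O)[C@]12CC(C)C(O[Si](CC)(CC)CC)[C@](C)(C[C@H]3[C@H](C)[C@@H](O[Si](C)(C)C(C)(C)C)CC[C@@]31C)C2=O
F6 | step 9 | C17 β-hydroxysilane (C17(OH)CH2SiMe3) | COC(=O)[C@]12CC(C)C(O[Si](CC)(CC)CC)[C@](C)(C[C@H]3[C@H](C)[C@@H](O[Si](C)(C)C(C)(C)C)CC[C@@]31C)C2(O)C[Si](C)(C)C
F7 | step 19 | dienyl pinacol boronate (C9–Bpin) | COC(=O)[C@]12C[C@@](C)(O)C(=O)[C@](C)(C[C@H]3C(C)=C(B4OC(C)(C)C(C)(C)O4)C(C(C)(C)O)=CC[C@@]31C)[C@]21CO1
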